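The numbers in the tables were computed with made-up constants; the scatter is artificial.

all flasks: solid substrate 0.10 M
- oak: precatalyst 6.9 µM; the very flask that is asked about, followed so far
- alder: precatalyst 4.6 µM; run made earlier
- flask: precatalyst 6.9 µM; time 25 min

| run | time / min | product / % | starting material / % |
|---|---|---|---|
| oak | 0.667 | 10.0 | 50.1 |
| oak | 2.00 | 64.0 | 36.1 |
| oak | 4.00 | 80.3 | 19.7 |
| oak | 5.00 | 79.4 | 21.0 |
| oak | 8.00 | 79.5 | 18.4 |
| oak | 10.0 | 79.7 | 20.2 |
| alder | 1.50 | 30.0 | 51.2 |
| alder | 3.00 | 73.5 | 25.7 |
| alder | 5.00 | 80.1 | 19.5 |
| alder | 6.00 | 79.5 | 19.8 |
| alder | 8.00 | 80.8 | 19.9 |
| alder | 10.0 | 80.3 | 19.7 |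

(scatter of a reading: 0.5 percentage points)

- amount of product at 25 min, in percent of the solid substrate charged
- concentration of starting material in solution at 25 min, in percent of saturation

- as a solid, counted per litre of solution: solid substrate
- at the start none of the solid substrate is in solution
- starting material is what solid substrate becomes in solution
- starting material means what is dissolved; the solid is not counted in it

The easy step came first: I added the two columns of each reading, since whatever fell short of the charge was still solid. On the first rung, the solution filled. In the oak run the sum was 60.1 % at 0.667 min, with starting material already at 50.1 %. I took the alder reading with solid present, 51.2 % at 1.50 min, as a floor for saturation.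

On the second rung, the solid went: the oak sum reached 100 % by 2.00 min, the alder sum 99.2 % by 3.00 min. On the third rung, the split showed no drift in either run, although the oak run had 1.50 times the precatalyst of the alder run; its starting material readings did stray, from 21.0 % at 5.00 min to 18.4 % at 8.00 min, against a scatter of 0.5 percentage points. The last rung was the asked time, 2.50 times the last reading.

So I carried one number: K, the equilibrium constant as read, product over starting material in the last readings of both runs, 4.01. I then reckoned only the small partner, the correction. For the oak flask, starting material came to 20.0 % of the charge, which left 80.0 % as product. Against the floor, that was at most 39.1 % of saturation.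

The forecast gave 80 % of product and 39 % of saturation, reasoning that “Catalyst death would have stopped the two runs at different points”. Mine agreed on product and held the saturation figure as an upper mark.

The flask gave 79.8 % of product and starting material at 36.7 % of saturation, under this scheme:

    starting material + enzyme ⇌ complex (K = 120 M⁻¹, k = 2.96 × 10⁵ M⁻¹ s⁻¹)
    complex ⇌ enzyme + product (K = 0.0330 M, k = 23300 min⁻¹)
    solid substrate ⇌ starting material, rate k3*(cs3 - [starting material]) while solid is left; crystals form when [starting material] > cs3 (solubility = 0.0550 M, k = 7.06 min⁻¹)
    precatalyst → enzyme (k = 0.381 min⁻¹)

Saturation was 0.055 M, which is 55.0 % of the charge. K went on to a second flask, the same one charged with 0.40 M of solid substrate and read at 25 min. There 31.8 % of its charge was still solid and starting material stood at 13.7 % of its charge, and K times that is 54.9 %, where that second flask held 54.4 % of product.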